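**Retrosynthetic overview**

1. The strategy rests on C4, a methyl-bearing tertiary C–O carbon flanked by C5–O (4,5-oxirane) and C6–O (12,6-butenolide): it is the carbinol carbon of (R)-linalool, whose vinyl group is C5=C6 and whose own oxygen becomes the oxirane oxygen.
2. Last disconnections: the C13 PMB ether (DDQ) and the 1,10-oxirane (peracid on the exposed face of E-C1=C10).
3. Key disconnection: C6–O (butenolide) and C5–O (oxirane) together, back to a ten-membered (1(10)E,5E)-4-hydroxy-trienoic acid with C12 cis to C6; iodine activates C5=C6, the carboxylate closes at C6, the C4 hydroxyl displaces the C5 iodide.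
4. Ring order: ten-membered carbocycle first (10-endo Heck, C6–C7, (Z)-enol triflate onto the linalool vinyl group), then butenolide and 4,5-oxirane in one operation, then the 1,10-oxirane.
5. Open chain: C8–C9 by Evans glycolate alkylation with the linalool-derived allylic iodide (sets C8), C7–C11 by Claisen acylation with a 3-(PMB-oxy)propanoate; the C12 ester is 2-(trimethylsilyl)ethyl so it can be cleaved beside the tiglate.

Key step: step 16

Remark: germacrane numbering is used throughout; (R)-linalool of high enantiomeric purity is assumed, since its carbinol carbon becomes C4 unchanged.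

**Route**

Step 1
Reactants: 1 (R)-linalool
Product: 2 (R)-3,7-dimethyl-3-(triethylsilyloxy)octa-1,6-diene
Conditions: Et3SiOTf, 2,6-lutidine, CH2Cl2, −78 to 0 °C
Reagents that add atoms: triethylsilyl triflate, CC[Si](CC)(CC)OS(=O)(=O)C(F)(F)F
Why: Silylation of a tertiary alcohol with a silyl triflate and a hindered base is routine and masks the C4 hydroxyl for the halide, enolate and triflation steps without touching the stereocentre.

Step 2
Reactants: 2 linalool triethylsilyl ether
Product: 3 (2E,6R)-2,6-dimethyl-6-(triethylsilyloxy)octa-2,7-dien-1-ol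
Conditions: SeO2 (cat.), t-BuOOH, salicylic acid (cat.), CH2Cl2, 0 °C to rt
Reagents that add atoms: tert-butyl hydroperoxide, CC(C)(C)OO
Why: Riley allylic oxidation with catalytic SeO2 (ene reaction, then [2,3]-shift) takes the E methyl group of a gem-dimethyl trisubstituted olefin, which puts the future C9 trans to C2 across C1=C10; the vinyl group has no allylic hydrogen.

Step 3
Reactants: 3 E-allylic alcohol
Product: 4 (2E,6R)-1-iodo-2,6-dimethyl-6-(triethylsilyloxy)octa-2,7-diene
Conditions: PPh3, I2, imidazole, CH2Cl2, 0 °C, used crude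
Reagents that add atoms: iodine, II
Why: Appel-type iodination of a primary allylic alcohol is an SN2 process at the primary carbon, without allylic shift, and gives the reactive iodide that glycolate enolates require.

Step 4
Reactants: 5 3,4-dimethoxybenzyl alcohol; 6 bromoacetic acid
Product: 7 2-[(3,4-dimethoxybenzyl)oxy]acetic acid
Conditions: NaH (2.2 equiv), THF, 0 °C to rt; aq. HCl to pH 3
Reagents that add atoms: none
Why: Williamson etherification of the alkoxide with the bromoacetate salt is the standard route to alkoxyacetic acids.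

Step 5
Reactants: 7 (3,4-dimethoxybenzyloxy)acetic acid; 8 (R)-4-benzyl-2-oxazolidinone
Product: 10 (R)-4-benzyl-3-{2-[(3,4-dimethoxybenzyl)oxy]acetyl}oxazolidin-2-one, via mixed pivalic anhydride 9 (not isolated)
Conditions: t-BuCOCl, Et3N, THF, −20 °C; then 8, LiCl, rt
Reagents that add atoms: none
Why: N-Acylation of an oxazolidinone through the mixed pivalic anhydride with LiCl and Et3N is the usual preparation of glycolate imides.

Step 6
Reactants: 10 glycolate imide; 4 allylic iodide
Product: 12 (4R)-4-benzyl-3-[(2S,4E,8R)-2-(3,4-dimethoxybenzyloxy)-4,8-dimethyl-8-(triethylsilyloxy)deca-4,9-dienoyl]oxazolidin-2-one, via sodium Z-enolate 11 (not isolated)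
Conditions: NaN(SiMe3)2, THF, −78 °C; then 4, −78 to −45 °C
Reagents that add atoms: none
Why: Evans alkylation of a glycolate imide: the chelated sodium Z-enolate is alkylated on the face away from the benzyl group, which with the (R)-auxiliary sets C8 as S.

Step 7
Reactants: 12 alkylated imide
Product: 13 (2S,4E,8R)-2-(3,4-dimethoxybenzyloxy)-N-methoxy-N,4,8-trimethyl-8-(triethylsilyloxy)deca-4,9-dienamide
Conditions: MeNHOMe·HCl, AlMe3, CH2Cl2, −10 °C to rt
Reagents that add atoms: N,O-dimethylhydroxylamine hydrochloride, CNOC.Cl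
Why: Aluminium-amide transamination of acyl oxazolidinones to Weinreb amides is well established for α-alkoxy imides, leaves C8 intact and returns the auxiliary.

Step 8
Reactants: 14 2-(trimethylsilyl)ethanol; 15 acryloyl chloride
Product: 16 2-(trimethylsilyl)ethyl acrylate
Conditions: Et3N, CH2Cl2, 0 °C
Reagents that add atoms: none
Why: Acylation of a primary alcohol by an acid chloride.

Step 9
Reactants: 16 2-(trimethylsilyl)ethyl acrylate; 17 4-methoxybenzyl alcohol
Product: 18 2-(trimethylsilyl)ethyl 3-[(4-methoxybenzyl)oxy]propanoate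
Conditions: PBu3 (10 mol%), MeCN, rt
Reagents that add atoms: none
Why: Phosphine-catalysed oxa-Michael addition of a primary alcohol to an acrylate is known and avoids the ester exchange that alkoxide catalysis would cause.

Step 10
Reactants: 18 3-(PMB-oxy)propanoate; 13 Weinreb amide
Product: 20 2-(trimethylsilyl)ethyl (4S,6E,10R)-4-(3,4-dimethoxybenzyloxy)-2-[(4-methoxybenzyloxy)methyl]-6,10-dimethyl-3-oxo-10-(triethylsilyloxy)dodeca-6,11-dienoate (C11 epimers), via lithium enolate 19 (not isolated)
Conditions: LiN(iPr)2, THF, −78 °C; then 13, −78 to −40 °C; aq. NH4Cl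
Reagents that add atoms: none
Why: Crossed Claisen acylation of an ester enolate by a Weinreb amide stops at the chelated tetrahedral adduct and releases the β-keto ester on work-up; C13 arrives already as its PMB ether, and the C11 centre is erased in the next step.

Step 11
Reactants: 20 β-keto ester
Product: 22 2-(trimethylsilyl)ethyl (2Z,4S,6E,10R)-4-(3,4-dimethoxybenzyloxy)-2-[(4-methoxybenzyloxy)methyl]-6,10-dimethyl-10-(triethylsilyloxy)-3-(trifluoromethylsulfonyloxy)dodeca-2,6,11-trienoate, via sodium enolate 21 (not isolated)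
Conditions: NaH, THF, 0 °C; then Tf2O, −78 to 0 °C
Reagents that add atoms: triflic anhydride, O=S(=O)(OS(=O)(=O)C(F)(F)F)C(F)(F)F
Why: O-Sulfonylation of the sodium-chelated enolate of a β-keto ester, in which enolate oxygen and ester carbonyl are held cis, is the known route to (Z)-enol triflates and places the triflate (the future C6 position) cis to C12.

Step 12
Reactants: 22 (Z)-enol triflate
Product: 23 2-(trimethylsilyl)ethyl (4R,8S)-8-(3,4-dimethoxybenzyloxy)-13-(4-methoxybenzyloxy)-4-(triethylsilyloxy)germacra-1(10)E,5E,7(11)-trien-12-oate (ten-membered ring, C12 cis to C6)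
Conditions: Pd(OAc)2 (10 mol%), PPh3 (20 mol%), Bu4NCl, KOAc, DMF (0.002 M), 70 °C
Reagents that add atoms: none
Why: Intramolecular Mizoroki–Heck reaction: the vinylpalladium species formed from the triflate and zerovalent palladium adds to the unsubstituted terminus of the C4 vinyl group (10-endo, C6–C7 bond), and syn β-hydride elimination, possible only from C6 because C4 is quaternary, should give the E C5=C6 olefin as tertiary allylic carbinol olefins do in the intermolecular reaction.

Step 13
Reactants: 23 macrocyclic triene ester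
Product: 24 2-(trimethylsilyl)ethyl (4R,8S)-8-hydroxy-13-(4-methoxybenzyloxy)-4-(triethylsilyloxy)germacra-1(10)E,5E,7(11)-trien-12-oate
Conditions: DDQ (1.1 equiv), CH2Cl2/pH 7 buffer, 0 °C
Reagents that add atoms: none
Why: Oxidative ether cleavage by DDQ is faster for the more electron-rich 3,4-dimethoxybenzyl ether than for a 4-methoxybenzyl ether, so the C8 hydroxyl should be freed while the C13 PMB ether stays.

Step 14
Reactants: 24 C8 alcohol; 25 tigloyl chloride
Product: 26 2-(trimethylsilyl)ethyl (4R,8S)-13-(4-methoxybenzyloxy)-8-tigloyloxy-4-(triethylsilyloxy)germacra-1(10)E,5E,7(11)-trien-12-oate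
Conditions: pyridine, DMAP (cat.), CH2Cl2, 0 °C to rt
Reagents that add atoms: none
Why: DMAP-catalysed acylation of a secondary allylic alcohol by an acid chloride; the C4 oxygen is still silylated and the tiglate (E) geometry is the stable one.

Step 15
Reactants: 26 tiglate ester
Product: 27 (4R,8S)-4-hydroxy-13-(4-methoxybenzyloxy)-8-tigloyloxygermacra-1(10)E,5E,7(11)-trien-12-oic acid
Conditions: Bu4NF, THF, 0 °C to rt; dilute aq. HCl to pH 5
Reagents that add atoms: none
Why: Fluoride cleaves the 2-(trimethylsilyl)ethyl ester by β-elimination and the tertiary silyl ether in the same operation, under conditions that should spare the tiglate and the PMB ether, which a hydroxide saponification would not.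

Step 16
Reactants: 27 hydroxy trienoic acid
Product: 29 (4R,5R,6S,8S)-4,5-epoxy-13-(4-methoxybenzyloxy)-8-tigloyloxygermacra-1(10)E,7(11)-dien-12,6-olide, via iodolactone 28 (not isolated)
Conditions: I2, NaHCO3, MeCN, 0 °C, dark; then Ag2O, rt
Reagents that add atoms: none
Why: Proposed new method: iodine adds reversibly to C5=C6; the C12 carboxylate, fixed cis to C6 on C7=C11, opens the iodonium at C6 anti to iodine (5-exo-trig, butenolide ring) to give the (5S)-iodide 28, and Ag2O then assists loss of iodide while the C4 hydroxyl attacks C5 from the rear (3-exo-tet, oxirane ring), silver being chosen because amine or carbonate bases are known to dehydroiodinate 5-(1-iodoalkyl)butenolides to ylidene butenolides. The closest known reactions are the iodolactonisation of (2Z,4E)-dienoic acids to 5-(1-iodoalkyl)butenolides and the closure of iodohydrins to epoxides; neither has been run on an E olefin held in a ten-membered ring, nor in tandem. C5 and C6 are set as a pair by the E geometry, because anti addition followed by inversion at C5 leaves both oxygens on one face of the former olefin, and C4 (from linalool, untouched) makes the oxirane trans, since C3 must stand anti to C6 for the rearside attack. The sense of the pair against C4 and C8 is decided by the olefin face that takes iodine: (5R,6S) needs iodine on the Si face of C5 and oxygen on the Re face of C6, a choice that the (4R) and (8S) centres must bias through the ring conformation. Because the carboxylate reaches C6 only from the C11 side, that iodine has to sit on the C8 side of the olefin, the side over which the C8–C3 bridge runs in the relaxed ring, and it is this demand on the ring, not either bond-forming event, that makes the step a proposal. Chemoselectivity rests on reversibility: an iodonium on C1=C10 or on the open face of C5=C6 has no oxygen in reach and should revert, and the tiglate and C7=C11 olefins are too electron-poor to take iodine.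

Step 17
Reactants: 29 epoxy butenolide
Product: 30 (1R,4R,5R,6S,8S,10R)-1,10:4,5-diepoxy-13-(4-methoxybenzyloxy)-8-tigloyloxygermacr-7(11)-en-12,6-olide
Conditions: mCPBA, CH2Cl2/aq. NaHCO3, 0 °C
Reagents that add atoms: 3-chloroperbenzoic acid, OOC(=O)c1cccc(Cl)c1
Why: Prilezhaev epoxidation takes the only electron-rich olefin, and attack on the exposed face of E-C1=C10, as in 4,5-epoxygermacr-1(10)-en-12,6-olides of the parthenolide type, should give the trans (1R,10R)-oxirane.

Step 18
Reactants: 30 PMB-protected diepoxide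
Product: 31 (1R,4R,5R,6S,8S,10R)-1,10:4,5-diepoxy-13-hydroxy-8-tigloyloxygermacr-7(11)-en-12,6-olide (CNP0111480.1)
Conditions: DDQ, CH2Cl2/pH 7 buffer, rt
Reagents that add atoms: none
Why: Oxidative removal of the PMB ether under buffered, near-neutral conditions should leave both oxiranes, the butenolide and the tiglate untouched.

**Compound list**

1 | (R)-linalool | C=C[C@](C)(O)CCC=C(C)C | starting material
2 | (R)-3,7-dimethyl-3-(triethylsilyloxy)octa-1,6-diene | C=C[C@](C)(O[Si](CC)(CC)CC)CCC=C(C)C | intermediate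
3 | (2E,6R)-2,6-dimethyl-6-(triethylsilyloxy)octa-2,7-dien-1-ol | C=C[C@](C)(O[Si](CC)(CC)CC)CC/C=C(\C)CO | intermediate
4 | (2E,6R)-1-iodo-2,6-dimethyl-6-(triethylsilyloxy)octa-2,7-diene | C=C[C@](C)(O[Si](CC)(CC)CC)CC/C=C(\C)CI | intermediate
5 | 3,4-dimethoxybenzyl alcohol | COc1ccc(CO)cc1OC | starting material
6 | bromoacetic acid | OC(=O)CBr | starting material
7 | 2-[(3,4-dimethoxybenzyl)oxy]acetic acid | COc1ccc(COCC(=O)O)cc1OC | intermediate
8 | (R)-4-benzyl-2-oxazolidinone | O=C1N[C@H](Cc2ccccc2)CO1 | starting material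
9 | 2-[(3,4-dimethoxybenzyl)oxy]acetic pivalic anhydride (not isolated) | COc1ccc(COCC(=O)OC(=O)C(C)(C)C)cc1OC | intermediate
10 | (R)-4-benzyl-3-{2-[(3,4-dimethoxybenzyl)oxy]acetyl}oxazolidin-2-one | COc1ccc(COCC(=O)N2[C@H](Cc3ccccc3)COC2=O)cc1OC | intermediate
11 | sodium Z-enolate of 10 (not isolated) | COc1ccc(CO/C=C(\[O-])N2[C@H](Cc3ccccc3)COC2=O)cc1OC.[Na+] | intermediate
12 | (4R)-4-benzyl-3-[(2S,4E,8R)-2-(3,4-dimethoxybenzyloxy)-4,8-dimethyl-8-(triethylsilyloxy)deca-4,9-dienoyl]oxazolidin-2-one | C=C[C@](C)(O[Si](CC)(CC)CC)CC/C=C(\C)C[C@H](OCc1ccc(OC)c(OC)c1)C(=O)N1[C@H](Cc2ccccc2)COC1=O | intermediate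
13 | (2S,4E,8R)-2-(3,4-dimethoxybenzyloxy)-N-methoxy-N,4,8-trimethyl-8-(triethylsilyloxy)deca-4,9-dienamide | C=C[C@](C)(O[Si](CC)(CC)CC)CC/C=C(\C)C[C@H](OCc1ccc(OC)c(OC)c1)C(=O)N(C)OC | intermediate
14 | 2-(trimethylsilyl)ethanol | C[Si](C)(C)CCO | starting material
15 | acryloyl chloride | C=CC(=O)Cl | starting material
16 | 2-(trimethylsilyl)ethyl acrylate | C=CC(=O)OCC[Si](C)(C)C | intermediate
17 | 4-methoxybenzyl alcohol | COc1ccc(CO)cc1 | starting material
18 | 2-(trimethylsilyl)ethyl 3-[(4-methoxybenzyl)oxy]propanoate | COc1ccc(COCCC(=O)OCC[Si](C)(C)C)cc1 | intermediate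
19 | lithium enolate of 18 (not isolated) | COc1ccc(COCC=C([O-])OCC[Si](C)(C)C)cc1.[Li+] | intermediate
20 | 2-(trimethylsilyl)ethyl (4S,6E,10R)-4-(3,4-dimethoxybenzyloxy)-2-[(4-methoxybenzyloxy)methyl]-6,10-dimethyl-3-oxo-10-(triethylsilyloxy)dodeca-6,11-dienoate | C=C[C@](C)(O[Si](CC)(CC)CC)CC/C=C(\C)C[C@H](OCc1ccc(OC)c(OC)c1)C(=O)C(COCc1ccc(OC)cc1)C(=O)OCC[Si](C)(C)C | intermediate
21 | sodium enolate of 20 (not isolated) | C=C[C@](C)(O[Si](CC)(CC)CC)CC/C=C(\C)C[C@H](OCc1ccc(OC)c(OC)c1)/C([O-])=C(\COCc1ccc(OC)cc1)C(=O)OCC[Si](C)(C)C.[Na+] | intermediate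
22 | 2-(trimethylsilyl)ethyl (2Z,4S,6E,10R)-4-(3,4-dimethoxybenzyloxy)-2-[(4-methoxybenzyloxy)methyl]-6,10-dimethyl-10-(triethylsilyloxy)-3-(trifluoromethylsulfonyloxy)dodeca-2,6,11-trienoate | C=C[C@](C)(O[Si](CC)(CC)CC)CC/C=C(\C)C[C@H](OCc1ccc(OC)c(OC)c1)/C(OS(=O)(=O)C(F)(F)F)=C(\COCc1ccc(OC)cc1)C(=O)OCC[Si](C)(C)C | intermediate
23 | 2-(trimethylsilyl)ethyl (4R,8S)-8-(3,4-dimethoxybenzyloxy)-13-(4-methoxybenzyloxy)-4-(triethylsilyloxy)germacra-1(10)E,5E,7(11)-trien-12-oate | COc1ccc(CO[C@H]2C/C(C)=C/CC[C@@](C)(O[Si](CC)(CC)CC)/C=C/C2=C(/COCc3ccc(OC)cc3)C(=O)OCC[Si](C)(C)C)cc1OC | intermediate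
24 | 2-(trimethylsilyl)ethyl (4R,8S)-8-hydroxy-13-(4-methoxybenzyloxy)-4-(triethylsilyloxy)germacra-1(10)E,5E,7(11)-trien-12-oate | O[C@H]1C/C(C)=C/CC[C@@](C)(O[Si](CC)(CC)CC)/C=C/C1=C(/COCc2ccc(OC)cc2)C(=O)OCC[Si](C)(C)C | intermediate
25 | tigloyl chloride, (E)-2-methylbut-2-enoyl chloride | C/C=C(\C)C(=O)Cl | starting material
26 | 2-(trimethylsilyl)ethyl (4R,8S)-13-(4-methoxybenzyloxy)-8-tigloyloxy-4-(triethylsilyloxy)germacra-1(10)E,5E,7(11)-trien-12-oate | C/C=C(\C)C(=O)O[C@H]1C/C(C)=C/CC[C@@](C)(O[Si](CC)(CC)CC)/C=C/C1=C(/COCc2ccc(OC)cc2)C(=O)OCC[Si](C)(C)C | intermediate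
27 | (4R,8S)-4-hydroxy-13-(4-methoxybenzyloxy)-8-tigloyloxygermacra-1(10)E,5E,7(11)-trien-12-oic acid | C/C=C(\C)C(=O)O[C@H]1C/C(C)=C/CC[C@@](C)(O)/C=C/C1=C(/COCc2ccc(OC)cc2)C(=O)O | intermediate
28 | (4R,5S,6S,8S)-4-hydroxy-5-iodo-13-(4-methoxybenzyloxy)-8-tigloyloxygermacra-1(10)E,7(11)-dien-12,6-olide (not isolated) | C/C=C(\C)C(=O)O[C@H]1C/C(C)=C/CC[C@@](C)(O)[C@@H](I)[C@H]2OC(=O)C(COCc3ccc(OC)cc3)=C12 | intermediate
29 | (4R,5R,6S,8S)-4,5-epoxy-13-(4-methoxybenzyloxy)-8-tigloyloxygermacra-1(10)E,7(11)-dien-12,6-olide | C/C=C(\C)C(=O)O[C@H]1C/C(C)=C/CC[C@@]2(C)O[C@@H]2[C@H]2OC(=O)C(COCc3ccc(OC)cc3)=C12 | intermediate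
30 | (1R,4R,5R,6S,8S,10R)-1,10:4,5-diepoxy-13-(4-methoxybenzyloxy)-8-tigloyloxygermacr-7(11)-en-12,6-olide | C/C=C(\C)C(=O)O[C@H]1C[C@@]2(C)O[C@@H]2CC[C@@]2(C)O[C@@H]2[C@H]2OC(=O)C(COCc3ccc(OC)cc3)=C12 | intermediate
31 | (1R,4R,5R,6S,8S,10R)-1,10:4,5-diepoxy-13-hydroxy-8-tigloyloxygermacr-7(11)-en-12,6-olide, CNP0111480.1 | C/C=C(\C)C(=O)O[C@H]1C[C@@]2(C)O[C@@H]2CC[C@@]2(C)O[C@@H]2[C@H]2OC(=O)C(CO)=C12 | target

**Step count and risks**

Total step count: 18. Longest linear sequence: 14 steps from (R)-linalool (steps 1–3, 6, 7, 10–18).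

Steps most likely to fail:

1. Step 16 (labelled step). The iodine may be unable to reach the ring-side face of the E olefin (Si at C5), which lies under the C8–C3 bridge. In that case no lactone forms, and an iodonium on the exposed face of C5=C6 or on C1=C10 may be captured across the ring by the other olefin (transannular C–C bond formation). A second failure process is delivery of iodine to the other diastereoface after a ring flip, giving the (5S,6R) pair. Fallback with known reactions, from 27: a catalytic amount of Ph3SiOReO3 (Et2O, 0 °C) should shift the tertiary C4 hydroxyl suprafacially to C6 (perrhenate 1,3-transposition of allylic alcohols), on the exposed face towards which the C4–O bond points. The (Z)-4-hydroxy-2-enoic acid so formed should lactonise at once to (8S)-13-(4-methoxybenzyloxy)-8-tigloyloxygermacra-1(10)E,4E,7(11)-trien-12,6-olide F1. mCPBA (2.2 equiv, CH2Cl2/aq. NaHCO3, 0 °C) should then epoxidise both trisubstituted E olefins from the outer face, as germacra-1(10),4-dien-12,6-olides do, and the route is rejoined at 30. In this variant the linalool oxygen ends as the lactone oxygen and both oxirane oxygens come from the peracid.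

2. Step 12. Ring closure to a strained ten-membered E,E-diene may lose to oligomerisation, and β-hydride elimination inside the medium ring may deliver the Z C5=C6 olefin. Fallback, from 22, moves the ring closure to a carbonyl addition at C6–C7:
   - HF·pyridine should free the tertiary alcohol, 2-(trimethylsilyl)ethyl (2Z,4S,6E,10R)-4-(3,4-dimethoxybenzyloxy)-10-hydroxy-2-[(4-methoxybenzyloxy)methyl]-6,10-dimethyl-3-(trifluoromethylsulfonyloxy)dodeca-2,6,11-trienoate F2.
   - Pyridinium chlorochromate, [C5H5NH][CrO3Cl] (CH2Cl2, rt; Babler–Dauben oxidative transposition) should give the 12-oxo-2Z,6E,10E-trienoate (E-enal) F3.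
   - A Nozaki–Hiyama–Kishi closure (CrCl2, NiCl2 cat., DMSO, high dilution) should join C7 to the aldehyde carbon C6, and the C6 alkoxide should lactonise onto the cis C12 ester to give (8S)-8-(3,4-dimethoxybenzyloxy)-13-(4-methoxybenzyloxy)germacra-1(10)E,4E,7(11)-trien-12,6-olide F4.
   - DDQ, as in step 13, should give the 8-hydroxy trienolide F5; 25 with pyridine and DMAP gives the 8-tigloyloxy trienolide F1, which is epoxidised twice as in the first fallback, and the route is rejoined at 30.
   - Here C6 would have to be set against C8 in the ring closure, and the iodine cascade is bypassed.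

3. Step 10. The enolate 19 may expel 4-methoxybenzyl oxide (β-elimination to the acrylate), and the α-alkoxy ketone may epimerise at C8 under the basic conditions. Fallback, from 13, builds the C7–C11 bond without a strong base:
   - iBu2AlH (THF, −78 °C) should give (2S,4E,8R)-2-(3,4-dimethoxybenzyloxy)-4,8-dimethyl-8-(triethylsilyloxy)deca-4,9-dienal F6.
   - Morita–Baylis–Hillman reaction with 16 (DABCO, neat) should give the 3-hydroxy-2-methylene ester F7.
   - Dess–Martin periodinane should give the 2-methylene-3-oxo ester F8.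
   - Conjugate addition of 17 (Et3N cat., CH2Cl2) returns to 20.

Further compounds
F1 | step 16 | (8S)-13-(4-methoxybenzyloxy)-8-tigloyloxygermacra-1(10)E,4E,7(11)-trien-12,6-olide (C6 as in the target) | C/C=C(\C)C(=O)O[C@H]1C/C(C)=C/CC/C(C)=C/[C@H]2OC(=O)C(COCc3ccc(OC)cc3)=C12
F2 | step 12 | 2-(trimethylsilyl)ethyl (2Z,4S,6E,10R)-4-(3,4-dimethoxybenzyloxy)-10-hydroxy-2-[(4-methoxybenzyloxy)methyl]-6,10-dimethyl-3-(trifluoromethylsulfonyloxy)dodeca-2,6,11-trienoate | C=C[C@](C)(O)CC/C=C(\C)C[C@H](OCc1ccc(OC)c(OC)c1)/C(OS(=O)(=O)C(F)(F)F)=C(\COCc1ccc(OC)cc1)C(=O)OCC[Si](C)(C)C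
F3 | step 12 | 2-(trimethylsilyl)ethyl (2Z,4S,6E,10E)-4-(3,4-dimethoxybenzyloxy)-2-[(4-methoxybenzyloxy)methyl]-6,10-dimethyl-12-oxo-3-(trifluoromethylsulfonyloxy)dodeca-2,6,10-trienoate | O=C/C=C(\C)CC/C=C(\C)C[C@H](OCc1ccc(OC)c(OC)c1)/C(OS(=O)(=O)C(F)(F)F)=C(\COCc1ccc(OC)cc1)C(=O)OCC[Si](C)(C)C
F4 | step 12 | (8S)-8-(3,4-dimethoxybenzyloxy)-13-(4-methoxybenzyloxy)germacra-1(10)E,4E,7(11)-trien-12,6-olide | COc1ccc(CO[C@H]2C/C(C)=C/CC/C(C)=C/[C@H]3OC(=O)C(COCc4ccc(OC)cc4)=C23)cc1OC
F5 | step 12 | (8S)-8-hydroxy-13-(4-methoxybenzyloxy)germacra-1(10)E,4E,7(11)-trien-12,6-olide | O[C@H]1C/C(C)=C/CC/C(C)=C/[C@H]2OC(=O)C(COCc3ccc(OC)cc3)=C12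
F6 | step 10 | (2S,4E,8R)-2-(3,4-dimethoxybenzyloxy)-4,8-dimethyl-8-(triethylsilyloxy)deca-4,9-dienal | C=C[C@](C)(O[Si](CC)(CC)CC)CC/C=C(\C)C[C@H](OCc1ccc(OC)c(OC)c1)C=O
F7 | step 10 | 2-(trimethylsilyl)ethyl (4S,6E,10R)-4-(3,4-dimethoxybenzyloxy)-3-hydroxy-6,10-dimethyl-2-methylene-10-(triethylsilyloxy)dodeca-6,11-dienoate | C=C[C@](C)(O[Si](CC)(CC)CC)CC/C=C(\C)C[C@H](OCc1ccc(OC)c(OC)c1)C(O)C(=C)C(=O)OCC[Si](C)(C)C
F8 | step 10 | 2-(trimethylsilyl)ethyl (4S,6E,10R)-4-(3,4-dimethoxybenzyloxy)-6,10-dimethyl-2-methylene-3-oxo-10-(triethylsilyloxy)dodeca-6,11-dienoate | C=C[C@](C)(O[Si](CC)(CC)CC)CC/C=C(\C)C[C@H](OCc1ccc(OC)c(OC)c1)C(=O)C(=C)C(=O)OCC[Si](C)(C)C
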